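## Structural features

The target is a sesquilignan-type pentol: a (2R,3R)-2,3-dibenzylbutane-1,4-diol in which one benzyl group is a guaiacyl unit (ring A) and the other benzylic CH2 sits on C5 of a 7-methoxy-2,3-dihydrobenzofuran (benzo ring B fused to dihydrofuran ring C). Ring C carries a second guaiacyl group (ring D) at C2 and a hydroxymethyl group at C3, trans to each other, (2S,3R). The four stereocentres form two adjacent pairs, C2/C3 of the chain and C2/C3 of ring C. The pairs are separated by a CH2–aryl spacer and cannot control one another, so each needs its own source of absolute configuration. The fragile points are the O1–C2 bond of ring C (a benzylic aryl ether on an oxygenated arene, sensitive to acid, to hydrogenolysis and, once the ring D phenol is free, to quinone methide formation), the two electron-rich phenols, and the chain stereocentres whenever they stand α to a ketone. The real difficulty is to put two different aryl groups on the two ends of a four-carbon unit that is otherwise symmetric, without a long differentiation of the ends. The feature used is that the chain without its aryl groups is C2-symmetric and that each benzylic carbon (the CH2 on ring A and the CH2 on C5 of ring B) is 1,4-related to the primary hydroxyl on the far stereocentre. That is the pattern of a γ-lactone, and taken twice it is the cis-fused bislactone 7, whose two carbonyl carbons become the two benzylic carbons.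

## Logic of the disconnections

**29 ⇒ 28 ⇒ 27 ⇒ 26 ⇒ 25 ⇒ 24 (no skeletal bond cut).** The three O–Si bonds and two O–acetyl bonds are protective. The two benzylic C–H bonds of 27 are traced back to C–OAc (26), C–OH (25) and C=O (24). The reason is that an aryl–CH2 bond next to a stereocentre is best made as an aryl–C(=O) bond. The gain is a 1,4-diketone with both carbonyl carbons on aryl rings. The demand is a deoxygenation that spares O1–C2 of ring C. For that reason the phenols are silylated, so that no benzyl ether has to be cleaved and ring D is never a free phenol under hydrogen, and the benzylic oxygens leave as acetates under neutral conditions.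

**24 ⇒ 22 + 7 + 9.** The bonds cut are C5 (ring B)–C(=O) and C1 (ring A)–C(=O). Cutting here gives three fragments that already hold all four stereocentres. Because 7 is C2-symmetric, its two electrophilic carbons are identical and need no differentiation. The demand is that each aryl metal adds once and stops, that the first stage touches one carbonyl only, and that the bridgeheads are not enolised.

**7 ⇒ 6 ⇒ 5.** The two lactone O–C(=O) bonds are cut (acyl transfer from the imide nitrogen to the hydroxyl oxygen), and the two C–OH bonds are traced to C–Si bonds. The reason is that a β-oxygen would be expelled from the enolate needed one step earlier, whereas silicon is not. The gain is a plain 2,3-disubstituted succinyl bis-imide. The demand is a C–Si oxidation with retention that leaves the α-centres alone, and lactonisation faster than epimerisation.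

**5 ⇒ 4 + 4.** The central C2–C3 bond is cut into two identical halves, which the C2 symmetry allows. The gain is a single three-carbon acyl unit and one auxiliary for both centres. The demand is an oxidative enolate coupling with facial control on both halves. This fixes the auxiliary as (R), because here the imide carbonyl ends as the benzylic carbon and the side arm as CH2OH.

**4 ⇒ 3 ⇒ 1 + 2.** The C–Si bond at the β-carbon (conjugate addition) and the N–C(=O) bond are cut. The gain is two commercial materials. The demand is conjugate silylation of an acrylimide without polymerisation.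

**22 ⇒ 21 ⇒ 20 ⇒ 19.** The O–Si bond is cut, C3–CH2OH is traced to C3–CO2Me, and the trans ester to its C3 epimer. The ester is kept because it activates C3 both for ring closure and for epimerisation. The demand is epimerisation without ring-opening β-elimination and a reduction that spares C–Br.

**19 ⇒ 18.** The C2–C3 bond of ring C is cut; C3 becomes a carbene carbon and C2 the CH2 of a benzyl aryl ether. The only C–H bond in reach is doubly activated (benzylic, α to oxygen), and both centres arise from an achiral open-chain precursor under catalyst control. The demand is enantio- and diastereocontrol.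

**18 ⇒ 17 ⇒ 13 + 16.** The C=N2 bond (diazo transfer) and the O–CH2 bond between O1 and the ring D benzylic carbon are cut. The gain is two simple arenes. The demand is etherification of a hindered phenol without ionising the 4-silyloxybenzyl partner.

**13 ⇒ 12 ⇒ 11 ⇒ 8 + 10.** The ester O–CH3 bond, the benzylic C–OH bond and the aryl–C bond ortho to the phenol are cut. The bromine of 8 blocks the para position and is the later C5 handle; 8 also serves as the source of 9. The demand is ortho-selective hydroxyalkylation and a benzylic reduction that leaves C–Br.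

**16 ⇒ 15 ⇒ 14 and 9 ⇒ 8.** Only O–Si bonds and one carbonyl reduction are involved; the gain is commodity starting materials.

## Other disconnections considered

**Alternative 1:** Ring C is cut at C3–C3a and traced back to the chroman-4-one A2, in which the future C3a is still bonded to the carbonyl carbon. In the forward sense A2 with PhI(OAc)2 and H2SO4 in HC(OMe)3 would form its enol ether, be iodinated at C3 by the trivalent iodine reagent, and rearrange by a 1,2-shift of the ring B carbon from the carbonyl carbon to C3. The former carbonyl carbon would end as the methyl ester of A1.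
- In its favour: compounds like A2 come from an o-hydroxyacetophenone and an aldehyde in a few steps, the trans ester should arise directly, and neither a diazo compound nor rhodium is needed. On step count for ring C it is the better of the two.
- Against it here: the single stereocentre of A2 can erode by reversible ring opening in strong acid. Ring D competes as a migrating group unless deactivated as the pivalate, and that ester cannot enter the aryllithium chemistry of step 16 and would have to be exchanged. The electron-rich rings are also exposed to an oxidant.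
- Comparison: A1 solves ring C only, so it would replace steps 6–13 and not the chosen key step. On structure the two plans are equal from A1 onward. Mechanistically the chosen route sets C2 in a catalyst-controlled C–H insertion with no racemisation channel, whereas here the configuration rests on a labile centre surviving a cationic rearrangement.

**Alternative 2:** Ring C is cut at both C2–C3 and O1–C2. The forward step would treat the sulfone A4 with Cs2CO3 to expel sulfinate and form the o-quinone methide A5. A benzylic ylide from the sulfonium salt A6 of a C2-symmetric chiral thiolane (the enantiomer that gives the (2S,3R) product) would add to the exocyclic carbon of A5 (C2–C3), and the phenoxide would then displace the sulfide at C2 (O1–C2, 5-exo-tet) to give A3.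
- In its favour: two bonds and the ring form in one convergent step, A3 arrives with C3 already at the protected alcohol level, and the anti-periplanar displacement should favour the trans isomer. On step economy for ring C it is clearly the better plan.
- Against it here: the absolute configuration would rest on a chiral sulfide acting through a semi-stabilised ylide on an alkyl-substituted quinone methide, the least secure combination for facial control. A5 has hydrogens next to the methide carbon and can tautomerise to a vinylphenol. A3 carries a benzyl ether on ring D, which brings back the hydrogenolysis problem unless it is redesigned.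
- Comparison: A3 has the same skeleton as 22, so this is a complement that could feed step 16. It is equal to the chosen plan on the final structure; it is weaker on mechanistic security of the stereocontrol.

**Alternative 3:** Ring C is cut at C2–C3 alone, back to the diazo ester A8 carrying an (S)-lactamide-derived ester. In the forward sense A8 would lose N2 on Rh2(DOSP)4 (dirhodium tetrakis[N-(4-dodecylphenylsulfonyl)prolinate], divalent rhodium; whichever enantiomer gives the (2S,3S) product), and the carbene carbon would insert into the benzylic C–H of the O1 benzyl ether to give the trans ester A7.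
- In its favour: it is the same bond and the same mechanism as step 12, so on structure and mechanism it is equal. It is better in two respects: the trans isomer forms directly, so step 13 is not needed, and the auxiliary makes the stereoisomers diastereomeric and separable, so optical purity can be secured by chromatography.
- Against it here: two extra operations attach the auxiliary, a stoichiometric chiral alcohol is used, and A7 carries a benzyl ether on ring D.
- Comparison: on step count it is about equal (one step saved, two added). As the centre of a plan it addresses ring C only and still needs the union with the chain that step 16 provides. The chosen route uses the catalyst-only variant and keeps the auxiliary variant as the fallback for step 12.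

Key step: step 16

**Remarks on the chemistry (assumptions and corrections)**

- Auxiliary: the oxidative enolate coupling is assumed to follow the facial preference of oxazolidinone enolate alkylations. On that basis an (S)-4-benzyl auxiliary would lead to the (1S,5S)-bislactone and the enantiomeric chain, because the imide carbonyl becomes the benzylic carbon and the side arm the CH2OH. The (R)-auxiliary 1 is therefore used.
- Catalyst sense: the sense of induction of Rh2(R-PTTL)4 in step 12 is assigned by analogy with related aryldiazoacetate insertions.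
- Protecting groups: both phenols are carried as triisopropylsilyl ethers and no benzyl ether is used, so ring C never meets hydrogen as a free 4-hydroxybenzyl aryl ether.

## Route

Step 1
Reactants: 1 (R)-4-benzyl-1,3-oxazolidin-2-one; 2 acryloyl chloride
Product: 3 (R)-3-acryloyl-4-benzyl-1,3-oxazolidin-2-one
Conditions: n-BuLi, THF, −78 °C; then 2, −78 → 0 °C
Reagents that add atoms: none
Why: N-acylation of the lithiated oxazolidinone by an acid chloride (imide formation); low temperature and prompt use limit polymerisation of the acrylimide; no stereocentre is formed.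

Step 2
Reactants: 3 (R)-3-acryloyl-4-benzyl-1,3-oxazolidin-2-one
Product: 4 (R)-4-benzyl-3-[3-(dimethylphenylsilyl)propanoyl]-1,3-oxazolidin-2-one
Conditions: PhMe2Si–Bpin, CuCl (5 mol %), IMes·HCl (5 mol %), NaOt-Bu (10 mol %), MeOH (2 equiv), THF, 0 °C
Reagents that add atoms: 2-[dimethyl(phenyl)silyl]-4,4,5,5-tetramethyl-1,3,2-dioxaborolane, C[Si](C)(B1OC(C)(C)C(C)(C)O1)c1ccccc1
Why: Copper-catalysed conjugate silyl transfer from the silylboronate (Cu–Si addition to the enoyl imide, then protonation of the copper enolate by methanol); the silyl group is a hydroxyl surrogate that cannot be lost by β-elimination from the enolate of step 3.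

Step 3
Reactants: 4 (R)-4-benzyl-3-[3-(dimethylphenylsilyl)propanoyl]-1,3-oxazolidin-2-one (two molecules)
Product: 5 (4R,4'R)-3,3'-[(2S,3S)-2,3-bis{[dimethyl(phenyl)silyl]methyl}butanedioyl]bis(4-benzyl-1,3-oxazolidin-2-one)
Conditions: LiN(i-Pr)2, THF, −78 °C; CuCl2, DMF, −78 °C → rt
Reagents that add atoms: none
Why: Oxidative homocoupling of the lithium Z-enolate by divalent copper; each enolate carbon should bond on the face away from the 4-benzyl group, as in Evans alkylations, which with the (R)-auxiliary gives the (2S,3S) centres; minor diastereomers are removed by chromatography or crystallisation.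

Step 4
Reactants: 5 (4R,4'R)-3,3'-[(2S,3S)-2,3-bis{[dimethyl(phenyl)silyl]methyl}butanedioyl]bis(4-benzyl-1,3-oxazolidin-2-one)
Product: 7 (1R,5R)-3,7-dioxabicyclo[3.3.0]octane-2,6-dione, via diol bis-imide 6 (not isolated)
Conditions: KBr, AcOOH, NaOAc, AcOH, rt; then TsOH (cat.), CH2Cl2, rt
Reagents that add atoms: peracetic acid, CC(=O)OO
Why: Fleming–Tamao oxidation (bromodesilylation of the phenyl group, then peracid-induced 1,2-shift from silicon to oxygen with retention, the stereocentres being one atom away and untouched) followed by acid-catalysed γ-lactonisation that expels the recoverable auxiliary; only the (2R,3R) diol can close both rings of the cis-fused bicycle.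

Step 5
Reactants: 8 4-bromo-2-methoxyphenol
Product: 9 (4-bromo-2-methoxyphenoxy)triisopropylsilane
Conditions: TIPSCl, imidazole, DMF, rt
Reagents that add atoms: chlorotriisopropylsilane, CC(C)[Si](Cl)(C(C)C)C(C)C
Why: Standard silylation of a phenol; the bulky aryl silyl ether is inert to tert-butyllithium at −78 °C and is removed by fluoride at the end.

Step 6
Reactants: 8 4-bromo-2-methoxyphenol; 10 glyoxylic acid (as monohydrate)
Product: 11 2-(5-bromo-2-hydroxy-3-methoxyphenyl)-2-hydroxyacetic acid (racemic)
Conditions: NaOH, H2O, rt → 40 °C; then HCl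
Reagents that add atoms: none
Why: Ortho-hydroxyalkylation of the phenoxide by glyoxylate (electrophilic aromatic substitution); the para position is blocked by bromine, so C6 is the only activated site; the new carbinol centre is racemic and is removed in step 7.

Step 7
Reactants: 11 2-(5-bromo-2-hydroxy-3-methoxyphenyl)-2-hydroxyacetic acid
Product: 13 methyl (5-bromo-2-hydroxy-3-methoxyphenyl)acetate, via arylacetic acid 12 (not isolated)
Conditions: SnCl2·2H2O, conc. HCl, AcOH, 90 °C; then MeOH, H2SO4 (cat.), reflux
Reagents that add atoms: methanol, CO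
Why: Reduction of the benzylic hydroxyl of a hydroxymandelic acid by SnCl2/HCl (the classical route to hydroxyphenylacetic acids), then Fischer esterification, which also opens any benzofuranone lactone formed; the aryl bromide is inert to both.

Step 8
Reactants: 14 vanillin (4-hydroxy-3-methoxybenzaldehyde)
Product: 15 3-methoxy-4-(triisopropylsilyloxy)benzaldehyde
Conditions: TIPSCl, imidazole, DMF, rt
Reagents that add atoms: chlorotriisopropylsilane, CC(C)[Si](Cl)(C(C)C)C(C)C
Why: Standard phenol silylation; this places on ring D a group that survives every later step up to the final fluoride treatment.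

Step 9
Reactants: 15 3-methoxy-4-(triisopropylsilyloxy)benzaldehyde
Product: 16 [3-methoxy-4-(triisopropylsilyloxy)phenyl]methanol
Conditions: NaBH4, MeOH, 0 °C
Reagents that add atoms: none
Why: Borohydride reduction of an aryl aldehyde; the aryl silyl ether is stable to brief exposure at 0 °C.

Step 10
Reactants: 13 methyl (5-bromo-2-hydroxy-3-methoxyphenyl)acetate; 16 [3-methoxy-4-(triisopropylsilyloxy)phenyl]methanol
Product: 17 methyl (5-bromo-3-methoxy-2-{[3-methoxy-4-(triisopropylsilyloxy)benzyl]oxy}phenyl)acetate
Conditions: PPh3, DIAD, THF, 0 °C → rt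
Reagents that add atoms: none
Why: Mitsunobu etherification with the phenol as the acidic partner and the primary benzylic alcohol as the electrophile; it avoids the labile 4-silyloxybenzyl halide.

Step 11
Reactants: 17 methyl (5-bromo-3-methoxy-2-{[3-methoxy-4-(triisopropylsilyloxy)benzyl]oxy}phenyl)acetate
Product: 18 methyl 2-diazo-2-(5-bromo-3-methoxy-2-{[3-methoxy-4-(triisopropylsilyloxy)benzyl]oxy}phenyl)acetate
Conditions: p-ABSA, DBU, MeCN, 0 °C → rt
Reagents that add atoms: 4-acetamidobenzenesulfonyl azide, CC(=O)Nc1ccc(cc1)S(=O)(=O)N=[N+]=[N-]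
Why: Regitz diazo transfer to the arylacetate enolate, the standard preparation of aryldiazoacetates.

Step 12
Reactants: 18 methyl 2-diazo-2-(5-bromo-3-methoxy-2-{[3-methoxy-4-(triisopropylsilyloxy)benzyl]oxy}phenyl)acetate
Product: 19 methyl (2S,3R)-cis-5-bromo-7-methoxy-2-[3-methoxy-4-(triisopropylsilyloxy)phenyl]-2,3-dihydro-1-benzofuran-3-carboxylate
Conditions: Rh2(R-PTTL)4 (1 mol %), toluene, −60 °C
Reagents that add atoms: none
Why: Intramolecular 1,5 C–H insertion of the donor/acceptor rhodium carbene into the benzylic C–H bond α to oxygen forms C2–C3 and closes ring C; with dirhodium tetrakis[N-phthaloyl-tert-leucinate] catalysts (divalent rhodium) this insertion is known to be cis-selective and enantioselective, and the (R)-catalyst is chosen to set C2 as S (C3 is corrected in step 13).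

Step 13
Reactants: 19 methyl (2S,3R)-cis-5-bromo-7-methoxy-2-[3-methoxy-4-(triisopropylsilyloxy)phenyl]-2,3-dihydro-1-benzofuran-3-carboxylate
Product: 20 methyl (2S,3S)-trans-5-bromo-7-methoxy-2-[3-methoxy-4-(triisopropylsilyloxy)phenyl]-2,3-dihydro-1-benzofuran-3-carboxylate
Conditions: DBU, toluene, 60 °C
Reagents that add atoms: none
Why: Base-mediated epimerisation at C3 through the ester enolate to the thermodynamically preferred trans isomer; C2 has no acidic hydrogen and is not affected, and the amidine base spares the aryl silyl ether.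

Step 14
Reactants: 20 methyl (2S,3S)-trans-5-bromo-7-methoxy-2-[3-methoxy-4-(triisopropylsilyloxy)phenyl]-2,3-dihydro-1-benzofuran-3-carboxylate
Product: 21 {(2S,3R)-trans-5-bromo-7-methoxy-2-[3-methoxy-4-(triisopropylsilyloxy)phenyl]-2,3-dihydro-1-benzofuran-3-yl}methanol
Conditions: LiBH4, THF–MeOH, 0 °C → rt
Reagents that add atoms: none
Why: Ester reduction by LiBH4, which leaves the aryl bromide and the silyl ether alone; the C3 descriptor changes from S to R only through the change in substituent priority.

Step 15
Reactants: 21 {(2S,3R)-trans-5-bromo-7-methoxy-2-[3-methoxy-4-(triisopropylsilyloxy)phenyl]-2,3-dihydro-1-benzofuran-3-yl}methanol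
Product: 22 (2S,3R)-trans-5-bromo-3-[(tert-butyldimethylsilyloxy)methyl]-7-methoxy-2-[3-methoxy-4-(triisopropylsilyloxy)phenyl]-2,3-dihydro-1-benzofuran
Conditions: TBSCl, imidazole, DMF, rt
Reagents that add atoms: tert-butylchlorodimethylsilane, CC(C)(C)[Si](C)(C)Cl
Why: Standard silylation of a primary alcohol; it gives the aryl bromide for the key step with no benzyl ether in the molecule.

Step 16
Reactants: 22 (2S,3R)-trans-5-bromo-3-[(tert-butyldimethylsilyloxy)methyl]-7-methoxy-2-[3-methoxy-4-(triisopropylsilyloxy)phenyl]-2,3-dihydro-1-benzofuran; 7 (1R,5R)-3,7-dioxabicyclo[3.3.0]octane-2,6-dione; 9 (4-bromo-2-methoxyphenoxy)triisopropylsilane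
Product: 24 (2R,3R)-1-{(2S,3R)-3-[(tert-butyldimethylsilyloxy)methyl]-7-methoxy-2-[3-methoxy-4-(triisopropylsilyloxy)phenyl]-2,3-dihydro-1-benzofuran-5-yl}-2,3-bis(hydroxymethyl)-4-[3-methoxy-4-(triisopropylsilyloxy)phenyl]butane-1,4-dione (in equilibrium with its bicyclic bis-hemiketal), via lactol lactone mono-adduct 23 (not isolated)
Conditions: 22, t-BuLi (2 equiv), THF, −78 °C, then CeCl3; added to 7 (1.5 equiv), THF, −78 °C; then aryl-CeCl2 from 9 (t-BuLi, CeCl3; 3.5 equiv), −78 → −40 °C; aq. NH4Cl
Reagents that add atoms: none
Why: Bromine–lithium exchange on 22 and transmetalation to the aryl-cerium dichloride give a nucleophile of low basicity that adds once to one lactone carbonyl of 7, and the resulting tetrahedral metal lactolate 23 does not collapse at −78 °C, so no ketone is exposed. Because 7 is C2-symmetric its two carbonyls are equivalent and a single mono-adduct forms; the second aryl-cerium (from 9) then attacks the remaining lactone carbonyl, and aqueous work-up releases the bis-hemiketal, which equilibrates with the diketone diol 24. The closest known reaction type is the mono-addition of aryllithium or aryl-cerium reagents to γ-lactones that stops at the lactol, as used for aryl C-glycosides; using two different aryl nucleophiles in sequence on one bislactone extends it to a three-component union. No ring is closed and no stereocentre is created: the two bridgehead centres of 7 are carried over untouched as C2 and C3 of the chain, and the two ring oxygens become the two primary hydroxyls. The selectivity needed is mono-addition in the first stage; it is secured by adding the limiting, valuable aryl-cerium to an excess of 7, and the symmetric bis-adduct that the cheap ring A reagent forms with surplus 7 is removed by chromatography. Enolisation at the bridgeheads is disfavoured by the cerium reagent and would in any case return the only possible cis ring fusion on reprotonation. The silyl ethers, the aryl methyl ethers and the O1–C2 bond of ring C are inert to these conditions.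

Step 17
Reactants: 24 (2R,3R)-1,4-diaryl-2,3-bis(hydroxymethyl)butane-1,4-dione (as in step 16)
Product: 26 (2R,3R)-1-{(2S,3R)-3-[(tert-butyldimethylsilyloxy)methyl]-7-methoxy-2-[3-methoxy-4-(triisopropylsilyloxy)phenyl]-2,3-dihydro-1-benzofuran-5-yl}-2,3-bis(acetoxymethyl)-4-[3-methoxy-4-(triisopropylsilyloxy)phenyl]butane-1,4-diyl diacetate (mixture of epimers at C1 and C4), via tetraol 25 (not isolated)
Conditions: NaBH4, MeOH–THF, −20 → 0 °C; concentrate; Ac2O, pyridine, DMAP (cat.), CH2Cl2, rt
Reagents that add atoms: acetic anhydride, CC(=O)OC(C)=O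
Why: Borohydride reduction of both aryl ketones through the open keto form (the carbinol configurations are irrelevant) and peracetylation of the crude tetraol, as in alditol acetate preparation; reduction at low temperature should outrun epimerisation or retro-aldol loss at the α-centres.

Step 18
Reactants: 26 tetraacetate (as in step 17)
Product: 27 (2R,3R)-2-[3-methoxy-4-(triisopropylsilyloxy)benzyl]-3-({(2S,3R)-3-[(tert-butyldimethylsilyloxy)methyl]-7-methoxy-2-[3-methoxy-4-(triisopropylsilyloxy)phenyl]-2,3-dihydro-1-benzofuran-5-yl}methyl)butane-1,4-diyl diacetate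
Conditions: H2 (1 atm), Pd/C, EtOAc, rt
Reagents that add atoms: none
Why: Hydrogenolysis of secondary benzylic acetates on electron-rich arenes over Pd/C proceeds under neutral conditions at room temperature; the O1–C2 bond of ring C is a hindered cyclic ether on a silylated, non-phenolic ring and no acid is present, so it should survive, and the silyl ethers and primary acetates are inert.

Step 19
Reactants: 27 diacetate (as in step 18)
Product: 29 (2R,3R)-2-(4-hydroxy-3-methoxybenzyl)-3-{[(2S,3R)-2-(4-hydroxy-3-methoxyphenyl)-3-(hydroxymethyl)-7-methoxy-2,3-dihydro-1-benzofuran-5-yl]methyl}butane-1,4-diol (target), via silylated diol 28 (not isolated)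
Conditions: K2CO3 (cat.), MeOH, rt; then TBAF, AcOH, THF, 0 °C → rt
Reagents that add atoms: none
Why: Zemplén-type methanolysis of the two primary acetates, then fluoride cleavage of the three silyl ethers, buffered with acetic acid so that the phenoxides do not open ring C through a quinone methide; no stereocentre is touched.

## Compound list

1 | (R)-4-benzyl-1,3-oxazolidin-2-one | O=C1N[C@H](Cc2ccccc2)CO1 | starting material
2 | acryloyl chloride | C=CC(Cl)=O | starting material
3 | (R)-3-acryloyl-4-benzyl-1,3-oxazolidin-2-one | C=CC(=O)N1[C@H](Cc2ccccc2)COC1=O | intermediate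
4 | (R)-4-benzyl-3-[3-(dimethylphenylsilyl)propanoyl]-1,3-oxazolidin-2-one | C[Si](C)(CCC(=O)N1[C@H](Cc2ccccc2)COC1=O)c1ccccc1 | intermediate
5 | (4R,4'R)-3,3'-[(2S,3S)-2,3-bis{[dimethyl(phenyl)silyl]methyl}butanedioyl]bis(4-benzyl-1,3-oxazolidin-2-one) | O=C(N1[C@H](Cc2ccccc2)COC1=O)[C@@H](C[Si](C)(C)c1ccccc1)[C@H](C[Si](C)(C)c1ccccc1)C(=O)N1[C@H](Cc2ccccc2)COC1=O | intermediate
6 | (4R,4'R)-3,3'-[(2R,3R)-2,3-bis(hydroxymethyl)butanedioyl]bis(4-benzyl-1,3-oxazolidin-2-one) | O=C(N1[C@H](Cc2ccccc2)COC1=O)[C@@H](CO)[C@H](CO)C(=O)N1[C@H](Cc2ccccc2)COC1=O | intermediate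
7 | (1R,5R)-3,7-dioxabicyclo[3.3.0]octane-2,6-dione (cis-fused bislactone) | O=C1[C@@H](CO2)[C@H](CO1)C2=O | intermediate
8 | 4-bromo-2-methoxyphenol | COc1cc(Br)ccc1O | starting material
9 | (4-bromo-2-methoxyphenoxy)triisopropylsilane | COc1cc(Br)ccc1O[Si](C(C)C)(C(C)C)C(C)C | intermediate
10 | glyoxylic acid (used as monohydrate) | O=CC(=O)O | starting material
11 | 2-(5-bromo-2-hydroxy-3-methoxyphenyl)-2-hydroxyacetic acid (racemic) | COc1cc(Br)cc(C(O)C(=O)O)c1O | intermediate
12 | (5-bromo-2-hydroxy-3-methoxyphenyl)acetic acid | COc1cc(Br)cc(CC(=O)O)c1O | intermediate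
13 | methyl (5-bromo-2-hydroxy-3-methoxyphenyl)acetate | COC(=O)Cc1cc(Br)cc(OC)c1O | intermediate
14 | vanillin | COc1cc(C=O)ccc1O | starting material
15 | 3-methoxy-4-(triisopropylsilyloxy)benzaldehyde | COc1cc(C=O)ccc1O[Si](C(C)C)(C(C)C)C(C)C | intermediate
16 | [3-methoxy-4-(triisopropylsilyloxy)phenyl]methanol | COc1cc(CO)ccc1O[Si](C(C)C)(C(C)C)C(C)C | intermediate
17 | methyl (5-bromo-3-methoxy-2-{[3-methoxy-4-(triisopropylsilyloxy)benzyl]oxy}phenyl)acetate | COC(=O)Cc1cc(Br)cc(OC)c1OCc1ccc(O[Si](C(C)C)(C(C)C)C(C)C)c(OC)c1 | intermediate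
18 | methyl 2-diazo-2-(5-bromo-3-methoxy-2-{[3-methoxy-4-(triisopropylsilyloxy)benzyl]oxy}phenyl)acetate | COC(=O)C(=[N+]=[N-])c1cc(Br)cc(OC)c1OCc1ccc(O[Si](C(C)C)(C(C)C)C(C)C)c(OC)c1 | intermediate
19 | methyl (2S,3R)-cis-5-bromo-7-methoxy-2-[3-methoxy-4-(triisopropylsilyloxy)phenyl]-2,3-dihydro-1-benzofuran-3-carboxylate | Brc1cc(OC)c2c(c1)[C@@H](C(=O)OC)[C@@H](c1ccc(O[Si](C(C)C)(C(C)C)C(C)C)c(OC)c1)O2 | intermediate
20 | methyl (2S,3S)-trans-5-bromo-7-methoxy-2-[3-methoxy-4-(triisopropylsilyloxy)phenyl]-2,3-dihydro-1-benzofuran-3-carboxylate | Brc1cc(OC)c2c(c1)[C@H](C(=O)OC)[C@@H](c1ccc(O[Si](C(C)C)(C(C)C)C(C)C)c(OC)c1)O2 | intermediate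
21 | {(2S,3R)-trans-5-bromo-7-methoxy-2-[3-methoxy-4-(triisopropylsilyloxy)phenyl]-2,3-dihydro-1-benzofuran-3-yl}methanol | Brc1cc(OC)c2c(c1)[C@H](CO)[C@@H](c1ccc(O[Si](C(C)C)(C(C)C)C(C)C)c(OC)c1)O2 | intermediate
22 | (2S,3R)-trans-5-bromo-3-[(tert-butyldimethylsilyloxy)methyl]-7-methoxy-2-[3-methoxy-4-(triisopropylsilyloxy)phenyl]-2,3-dihydro-1-benzofuran | Brc1cc(OC)c2c(c1)[C@H](CO[Si](C)(C)C(C)(C)C)[C@@H](c1ccc(O[Si](C(C)C)(C(C)C)C(C)C)c(OC)c1)O2 | intermediate
23 | (1R,5R)-6-hydroxy-6-(dihydrobenzofuran-5-yl of 22)-3,7-dioxabicyclo[3.3.0]octan-2-one (lactol lactone mono-adduct, formed as its metal alkoxide, configuration at C6 open) | OC1(c3cc(OC)c4c(c3)[C@H](CO[Si](C)(C)C(C)(C)C)[C@@H](c3ccc(O[Si](C(C)C)(C(C)C)C(C)C)c(OC)c3)O4)[C@@H](CO2)[C@H](CO1)C2=O | intermediate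
24 | (2R,3R)-1-(dihydrobenzofuran-5-yl of 22)-2,3-bis(hydroxymethyl)-4-[3-methoxy-4-(triisopropylsilyloxy)phenyl]butane-1,4-dione | COc1cc(C(=O)[C@@H](CO)[C@H](CO)C(=O)c2cc(OC)c3c(c2)[C@H](CO[Si](C)(C)C(C)(C)C)[C@@H](c2ccc(O[Si](C(C)C)(C(C)C)C(C)C)c(OC)c2)O3)ccc1O[Si](C(C)C)(C(C)C)C(C)C | intermediate
25 | (2R,3R)-1,4-diaryl-2,3-bis(hydroxymethyl)butane-1,4-diol corresponding to 24 (epimers at C1 and C4) | COc1cc(C(O)[C@@H](CO)[C@H](CO)C(O)c2cc(OC)c3c(c2)[C@H](CO[Si](C)(C)C(C)(C)C)[C@@H](c2ccc(O[Si](C(C)C)(C(C)C)C(C)C)c(OC)c2)O3)ccc1O[Si](C(C)C)(C(C)C)C(C)C | intermediate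
26 | tetraacetate of 25 (epimers at C1 and C4) | COc1cc(C(OC(C)=O)[C@@H](COC(C)=O)[C@H](COC(C)=O)C(OC(C)=O)c2cc(OC)c3c(c2)[C@H](CO[Si](C)(C)C(C)(C)C)[C@@H](c2ccc(O[Si](C(C)C)(C(C)C)C(C)C)c(OC)c2)O3)ccc1O[Si](C(C)C)(C(C)C)C(C)C | intermediate
27 | (2R,3R)-2-[3-methoxy-4-(triisopropylsilyloxy)benzyl]-3-[(dihydrobenzofuran-5-yl of 22)methyl]butane-1,4-diyl diacetate | COc1cc(C[C@@H](COC(C)=O)[C@H](COC(C)=O)Cc2cc(OC)c3c(c2)[C@H](CO[Si](C)(C)C(C)(C)C)[C@@H](c2ccc(O[Si](C(C)C)(C(C)C)C(C)C)c(OC)c2)O3)ccc1O[Si](C(C)C)(C(C)C)C(C)C | intermediate
28 | (2R,3R)-butane-1,4-diol corresponding to 27 (three silyl ethers intact) | COc1cc(C[C@@H](CO)[C@H](CO)Cc2cc(OC)c3c(c2)[C@H](CO[Si](C)(C)C(C)(C)C)[C@@H](c2ccc(O[Si](C(C)C)(C(C)C)C(C)C)c(OC)c2)O3)ccc1O[Si](C(C)C)(C(C)C)C(C)C | intermediate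
29 | (2R,3R)-2-(4-hydroxy-3-methoxybenzyl)-3-{[(2S,3R)-2-(4-hydroxy-3-methoxyphenyl)-3-(hydroxymethyl)-7-methoxy-2,3-dihydro-1-benzofuran-5-yl]methyl}butane-1,4-diol | COc1cc(C[C@@H](CO)[C@H](CO)Cc2cc(OC)c3c(c2)[C@H](CO)[C@@H](c2ccc(O)c(OC)c2)O3)ccc1O | target

## Step count and least certain steps

Total step count: 19. Longest linear sequence: 12 steps (steps 6, 7 and 10–19).

**Step 16 (key step).** The likely failures are collapse of the first lactolate to a ketone followed by a second attack at the same carbon, statistical attack of the first aryl reagent on both carbonyls, and loss of aryl metal through enolisation of the bridgeheads. The fallback sets out from 7 and returns at 24.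
- 7 is opened with MeNH(OMe)·HCl and Me3Al to the bis(N-methoxy-N-methylamide) diol F1.
- F1 is silylated with TESCl and imidazole to the bis(triethylsilyl) ether F2.
- The aryllithium from 22 (limiting) and then the aryllithium from 9 are added in sequence to F2. The chelated amide adducts are stable until work-up, which then gives the diketone bis(triethylsilyl) ether F3.
- PPTS in MeOH removes the two primary triethylsilyl ethers selectively and gives 24.

**Step 18.** The likely failures are hydrogenolytic opening of the O1–C2 bond of ring C, incomplete cleavage of the more hindered benzylic acetate, or elimination to a styrene with loss of chain configuration on re-saturation. The fallback is a radical deoxygenation that sets out from 25 (isolated for this purpose) and returns at 29.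
- Selective silylation of the two primary hydroxyls (TBSCl, imidazole, −20 °C) gives the bis-silyl benzylic diol F4.
- 1,1'-Thiocarbonyldiimidazole gives the bis(imidazole-1-carbothioate) F5.
- Bu3SnH and AIBN in toluene (Barton–McCombie) give the fully silylated deoxy compound F6.
- TBAF/AcOH gives 29.

**Step 12.** The likely failure is insufficient enantio- or cis-selectivity of the carbene insertion for this substitution pattern (a methoxy group flanking the ether oxygen), or diversion of the carbene to dimerisation or oxonium ylide pathways. The fallback uses auxiliary plus catalyst control; it sets out from 17 and returns at 21.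
- Mild hydrolysis with Me3SnOH gives the arylacetic acid F7.
- Esterification with (S)-2-hydroxy-1-(pyrrolidin-1-yl)propan-1-one (EDC, DMAP) gives the lactamide ester F8.
- Diazo transfer (p-ABSA, DBU) gives the diazo ester F9.
- Rh2(DOSP)4 (divalent rhodium), as the enantiomer that leads to the (2S,3S) series, should give the trans insertion product F10 directly, with stereoisomers separable as diastereomers.
- LiBH4 removes the auxiliary reductively and gives 21.

**Step 3.** The likely failure is low conversion or poor facial selectivity in the enolate dimerisation, with α-chlorination by CuCl2 as a side path. The fallback builds the succinate stepwise by displacement of an α-triflyloxy ester with a chiral imide enolate, a known route to 2,3-disubstituted succinates; it sets out from 4 and returns at 7.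
- Methyl (S)-3-(benzyloxy)-2-hydroxypropanoate F11 is converted (Tf2O, 2,6-lutidine) to its triflate F12.
- The sodium enolate of 4 (NaN(SiMe3)2, −78 °C) displaces the triflate with inversion and gives the succinate F13.
- Fleming–Tamao oxidation and lactonisation onto the methyl ester give the lactone imide F14.
- Hydrogenolysis of the benzyl ether (H2, Pd/C) frees the second hydroxymethyl group, which lactonises with loss of 1 to give 7.

## Further compounds

F1 | step 16 | (2R,3R)-2,3-bis(hydroxymethyl)-N1,N4-dimethoxy-N1,N4-dimethylbutanediamide | CON(C)C(=O)[C@@H](CO)[C@H](CO)C(=O)N(C)OC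
F2 | step 16 | (2R,3R)-N1,N4-dimethoxy-N1,N4-dimethyl-2,3-bis[(triethylsilyloxy)methyl]butanediamide | CON(C)C(=O)[C@@H](CO[Si](CC)(CC)CC)[C@H](CO[Si](CC)(CC)CC)C(=O)N(C)OC
F3 | step 16 | bis(triethylsilyl) ether of 24 at the two primary hydroxyls | COc1cc(C(=O)[C@@H](CO[Si](CC)(CC)CC)[C@H](CO[Si](CC)(CC)CC)C(=O)c2cc(OC)c3c(c2)[C@H](CO[Si](C)(C)C(C)(C)C)[C@@H](c2ccc(O[Si](C(C)C)(C(C)C)C(C)C)c(OC)c2)O3)ccc1O[Si](C(C)C)(C(C)C)C(C)C
F4 | step 18 | bis(tert-butyldimethylsilyl) ether of 25 at the two primary hydroxyls (epimers at C1 and C4) | COc1cc(C(O)[C@@H](CO[Si](C)(C)C(C)(C)C)[C@H](CO[Si](C)(C)C(C)(C)C)C(O)c2cc(OC)c3c(c2)[C@H](CO[Si](C)(C)C(C)(C)C)[C@@H](c2ccc(O[Si](C(C)C)(C(C)C)C(C)C)c(OC)c2)O3)ccc1O[Si](C(C)C)(C(C)C)C(C)C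
F5 | step 18 | bis(1H-imidazole-1-carbothioate) of F4 at the two benzylic oxygens | COc1cc(C(OC(=S)n2ccnc2)[C@@H](CO[Si](C)(C)C(C)(C)C)[C@H](CO[Si](C)(C)C(C)(C)C)C(OC(=S)n2ccnc2)c2cc(OC)c3c(c2)[C@H](CO[Si](C)(C)C(C)(C)C)[C@@H](c2ccc(O[Si](C(C)C)(C(C)C)C(C)C)c(OC)c2)O3)ccc1O[Si](C(C)C)(C(C)C)C(C)C
F6 | step 18 | bis(tert-butyldimethylsilyl) ether of 28 at the two chain hydroxyls | COc1cc(C[C@@H](CO[Si](C)(C)C(C)(C)C)[C@H](CO[Si](C)(C)C(C)(C)C)Cc2cc(OC)c3c(c2)[C@H](CO[Si](C)(C)C(C)(C)C)[C@@H](c2ccc(O[Si](C(C)C)(C(C)C)C(C)C)c(OC)c2)O3)ccc1O[Si](C(C)C)(C(C)C)C(C)C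
F7 | step 12 | (5-bromo-3-methoxy-2-{[3-methoxy-4-(triisopropylsilyloxy)benzyl]oxy}phenyl)acetic acid | OC(=O)Cc1cc(Br)cc(OC)c1OCc1ccc(O[Si](C(C)C)(C(C)C)C(C)C)c(OC)c1
F8 | step 12 | (S)-1-oxo-1-(pyrrolidin-1-yl)propan-2-yl ester of F7 | C[C@H](OC(=O)Cc1cc(Br)cc(OC)c1OCc1ccc(O[Si](C(C)C)(C(C)C)C(C)C)c(OC)c1)C(=O)N1CCCC1
F9 | step 12 | (S)-1-oxo-1-(pyrrolidin-1-yl)propan-2-yl 2-diazo-2-arylacetate from F8 | C[C@H](OC(=O)C(=[N+]=[N-])c1cc(Br)cc(OC)c1OCc1ccc(O[Si](C(C)C)(C(C)C)C(C)C)c(OC)c1)C(=O)N1CCCC1
F10 | step 12 | (S)-1-oxo-1-(pyrrolidin-1-yl)propan-2-yl (2S,3S)-trans-5-bromo-7-methoxy-2-[3-methoxy-4-(triisopropylsilyloxy)phenyl]-2,3-dihydro-1-benzofuran-3-carboxylate | Brc1cc(OC)c2c(c1)[C@H](C(=O)O[C@@H](C)C(=O)N1CCCC1)[C@@H](c1ccc(O[Si](C(C)C)(C(C)C)C(C)C)c(OC)c1)O2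
F11 | step 3 | methyl (S)-3-(benzyloxy)-2-hydroxypropanoate | COC(=O)[C@@H](O)COCc1ccccc1
F12 | step 3 | methyl (S)-3-(benzyloxy)-2-{[(trifluoromethyl)sulfonyl]oxy}propanoate | COC(=O)[C@@H](OS(=O)(=O)C(F)(F)F)COCc1ccccc1
F13 | step 3 | methyl (2R,3S)-2-[(benzyloxy)methyl]-4-[(R)-4-benzyl-2-oxo-1,3-oxazolidin-3-yl]-3-{[dimethyl(phenyl)silyl]methyl}-4-oxobutanoate | O=C(N1[C@H](Cc2ccccc2)COC1=O)[C@@H](C[Si](C)(C)c1ccccc1)[C@H](COCc1ccccc1)C(=O)OC
F14 | step 3 | (R)-4-benzyl-3-{[(3R,4R)-4-[(benzyloxy)methyl]-5-oxooxolan-3-yl]carbonyl}-1,3-oxazolidin-2-one (cis) | O=C(N1[C@H](Cc3ccccc3)COC1=O)[C@@H](CO2)[C@H](COCc1ccccc1)C2=O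
A1 | alternative 1 | methyl (2S,3S)-trans-5-bromo-7-methoxy-2-[3-methoxy-4-(pivaloyloxy)phenyl]-2,3-dihydro-1-benzofuran-3-carboxylate | Brc1cc(OC)c2c(c1)[C@H](C(=O)OC)[C@@H](c1ccc(OC(=O)C(C)(C)C)c(OC)c1)O2
A2 | alternative 1 | (2S)-6-bromo-8-methoxy-2-[3-methoxy-4-(pivaloyloxy)phenyl]chroman-4-one | O=C1C[C@@H](c2ccc(OC(=O)C(C)(C)C)c(OC)c2)Oc2c(OC)cc(Br)cc12
A3 | alternative 2 | (2S,3R)-trans-2-[4-(benzyloxy)-3-methoxyphenyl]-5-bromo-3-[(tert-butyldimethylsilyloxy)methyl]-7-methoxy-2,3-dihydro-1-benzofuran | Brc1cc(OC)c2c(c1)[C@H](CO[Si](C)(C)C(C)(C)C)[C@@H](c1ccc(OCc3ccccc3)c(OC)c1)O2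
A4 | alternative 2 | 4-bromo-2-[2-(tert-butyldimethylsilyloxy)-1-(4-methylbenzenesulfonyl)ethyl]-6-methoxyphenol (racemic) | COc1cc(Br)cc(C(CO[Si](C)(C)C(C)(C)C)S(=O)(=O)c2ccc(C)cc2)c1O
A5 | alternative 2 | 4-bromo-6-[2-(tert-butyldimethylsilyloxy)ethylidene]-2-methoxycyclohexa-2,4-dien-1-one (o-quinone methide) | COC1=CC(Br)=CC(=CCO[Si](C)(C)C(C)(C)C)C1=O
A6 | alternative 2 | trans-1-[4-(benzyloxy)-3-methoxybenzyl]-2,5-dimethylthiolan-1-ium trifluoromethanesulfonate (one enantiomer of the sulfide; the structure does not show its hand) | CC1CCC(C)[S+]1Cc1ccc(OCc2ccccc2)c(OC)c1.[O-]S(=O)(=O)C(F)(F)F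
A7 | alternative 3 | (S)-1-oxo-1-(pyrrolidin-1-yl)propan-2-yl (2S,3S)-trans-2-[4-(benzyloxy)-3-methoxyphenyl]-5-bromo-7-methoxy-2,3-dihydro-1-benzofuran-3-carboxylate | Brc1cc(OC)c2c(c1)[C@H](C(=O)O[C@@H](C)C(=O)N1CCCC1)[C@@H](c1ccc(OCc3ccccc3)c(OC)c1)O2
A8 | alternative 3 | (S)-1-oxo-1-(pyrrolidin-1-yl)propan-2-yl 2-(2-{[4-(benzyloxy)-3-methoxybenzyl]oxy}-5-bromo-3-methoxyphenyl)-2-diazoacetate | [N-]=[N+]=C(C(=O)O[C@@H](C)C(=O)N1CCCC1)c1cc(Br)cc(OC)c1OCc1ccc(OCc2ccccc2)c(OC)c1
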